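**Plan**

1. Positions follow carotenoid numbering: the seco half is C1–C15 (C3 carries the myristate, C5 and C6 are the ketones) and the triol half is primed. The retrosynthesis cuts the C14–C15 single bond between the methyl-branched C13=C14 alkene and the C15=C15' ethene unit, giving a C14 alkenyl iodide (seco half) and a C15 pentaenylstannane (triol half), joined last by Stille coupling.
2. Enabling feature: both ends are the same 1,1,5-trimethylcyclohexane ring oxygenated at C3, C5 and C6, and the seco end is that ring with its C5–C6 glycol bond cut. One C18 triol tetraenyl iodide therefore serves both halves, and the left ring is a temporary ring, opened by Pb(OAc)4 after 3-O-myristoylation.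
3. Further cuts: C15=C15' comes from (E)-1,2-bis(tributylstannyl)ethene (C14'–C15' bond), C11=C12 and C7=C8 from Horner–Wadsworth–Emmons reactions, and C6–C7 from carbonylation of an enol triflate.
4. Forward order: ring → C7 → 5,6-epoxide → trans-5,6-diol → C8–C11 → C12–C14–I → divergence (stannane on one side, myristate then glycol cleavage on the other) → C14–C15.
5. Stereochemistry: C3 and C3' come from C4 of (4R,6R)-4-hydroxy-2,2,6-trimethylcyclohexanone. C5' and C6' come from a tartrate-controlled epoxidation syn to C3–O followed by invertive water attack at C5. All alkenes are E by syn-carboalumination, E-selective olefinations and stereoretentive couplings.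

Key step: step 19

Assumption: (4R,6R)-4-hydroxy-2,2,6-trimethylcyclohexanone (the levodione-derived zeaxanthin building block) is taken as a purchasable chiral-pool ketone.

**Route**

Step 1
Reactants: 1 prop-2-yn-1-ol
Product: 3 (2E)-3-iodo-2-methylprop-2-en-1-ol, via alkenylalane 2 (not isolated)
Conditions: AlMe3 (3 equiv), Cp2ZrCl2 (0.25 equiv), CH2Cl2, 0 °C to rt; then I2, THF, −30 to 0 °C
Reagents that add atoms: trimethylaluminium C[Al](C)C; iodine II
Why: Zirconium-catalysed Negishi carboalumination adds Me and Al syn across the alkyne (Me to the internal carbon), and iodinolysis of the C–Al bond with retention should give the E-iodide that later becomes C13(Me)=C14–I.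

Step 2
Reactants: 3 (2E)-3-iodo-2-methylprop-2-en-1-ol
Product: 4 (1E)-3-bromo-1-iodo-2-methylprop-1-ene
Conditions: CBr4, PPh3, CH2Cl2, 0 °C
Reagents that add atoms: carbon tetrabromide BrC(Br)(Br)Br
Why: Appel bromination of the primary allylic alcohol is neutral and should leave the alkenyl iodide and its geometry untouched.

Step 3
Reactants: 4 (1E)-3-bromo-1-iodo-2-methylprop-1-ene
Product: 5 diethyl [(2E)-3-iodo-2-methylprop-2-en-1-yl]phosphonate
Conditions: P(OEt)3 (neat), 90 °C
Reagents that add atoms: triethyl phosphite CCOP(OCC)OCC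
Why: Michaelis–Arbuzov reaction takes place at the allylic bromide only, since the sp2 C–I bond is inert to the phosphite.

Step 4
Reactants: 6 (4R,6R)-4-hydroxy-2,2,6-trimethylcyclohexan-1-one
Product: 7 (4R,6R)-4-(tert-butyldimethylsilyloxy)-2,2,6-trimethylcyclohexan-1-one
Conditions: TBSCl, imidazole, DMF, rt
Reagents that add atoms: tert-butyldimethylsilyl chloride CC(C)(C)[Si](C)(C)Cl
Why: Standard silylation of the secondary alcohol protects the future C3/C3' oxygen through the enolate, hydride and olefination steps.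

Step 5
Reactants: 7 (4R,6R)-4-(tert-butyldimethylsilyloxy)-2,2,6-trimethylcyclohexan-1-one
Product: 9 (4R)-4-(tert-butyldimethylsilyloxy)-2,6,6-trimethylcyclohex-1-en-1-yl trifluoromethanesulfonate, via lithium enolate 8 (not isolated)
Conditions: LiN(iPr)2, THF, −78 °C; then PhNTf2, −78 °C to rt
Reagents that add atoms: N-phenylbis(trifluoromethanesulfonimide) O=S(=O)(N(c1ccccc1)S(=O)(=O)C(F)(F)F)C(F)(F)F
Why: Only C6 carries an α-hydrogen (C2 is quaternary), so enolate O-triflation should give a single tetrasubstituted enol triflate, the future C5=C6 alkene.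

Step 6
Reactants: 9 (4R)-4-(tert-butyldimethylsilyloxy)-2,6,6-trimethylcyclohex-1-en-1-yl trifluoromethanesulfonate
Product: 10 methyl (4R)-4-(tert-butyldimethylsilyloxy)-2,6,6-trimethylcyclohex-1-ene-1-carboxylate
Conditions: Pd(OAc)2 (5 mol %), PPh3 (10 mol %), CO (1 atm), MeOH, Et3N, DMF, 50 °C
Reagents that add atoms: carbon monoxide [C-]#[O+]; methanol CO
Why: Palladium-catalysed alkoxycarbonylation (oxidative addition of zerovalent palladium to the enol triflate, CO insertion, methanolysis) installs C7 on the hindered tetrasubstituted alkene.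

Step 7
Reactants: 10 methyl (4R)-4-(tert-butyldimethylsilyloxy)-2,6,6-trimethylcyclohex-1-ene-1-carboxylate
Product: 11 [(4R)-4-(tert-butyldimethylsilyloxy)-2,6,6-trimethylcyclohex-1-en-1-yl]methanol
Conditions: iBu2AlH (2.5 equiv), CH2Cl2, −78 to 0 °C
Reagents that add atoms: none
Why: 1,2-Reduction of the conjugated ester by the aluminium hydride gives the allylic alcohol that directs the next epoxidation.

Step 8
Reactants: 11 [(4R)-4-(tert-butyldimethylsilyloxy)-2,6,6-trimethylcyclohex-1-en-1-yl]methanol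
Product: 12 [(1S,4S,6S)-4-(tert-butyldimethylsilyloxy)-2,2,6-trimethyl-7-oxabicyclo[4.1.0]heptan-1-yl]methanol
Conditions: Ti(OiPr)4 (0.3 equiv), L-(+)-diethyl tartrate (0.36 equiv), t-BuOOH (2 equiv), 4 Å molecular sieves, CH2Cl2, −20 °C
Reagents that add atoms: tert-butyl hydroperoxide CC(C)(C)OO
Why: Katsuki–Sharpless epoxidation under reagent control: L-(+)-tartrate should deliver oxygen to the alkene face cis to the C3 silyloxy group (the enantiomeric tartrate gives the trans epoxide), which fixes C6 and prepares C5 for inversion.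

Step 9
Reactants: 12 [(1S,4S,6S)-4-(tert-butyldimethylsilyloxy)-2,2,6-trimethyl-7-oxabicyclo[4.1.0]heptan-1-yl]methanol
Product: 13 (1R,2S,5S)-5-(tert-butyldimethylsilyloxy)-2-(hydroxymethyl)-1,3,3-trimethylcyclohexane-1,2-diol
Conditions: HClO4 (5 mol %), THF–H2O (3:1), 0 °C
Reagents that add atoms: water O
Why: Specific-acid-catalysed epoxide hydrolysis: water should open the protonated epoxide at C5 (tertiary, remote from the electron-withdrawing CH2OH and the neopentyl C1) by trans-diaxial attack anti to the epoxide oxygen, so C5 is inverted and C6 retained to give the (5R,6S) trans-diol, while the cold dilute acid should spare the silyl ether.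

Step 10
Reactants: 13 (1R,2S,5S)-5-(tert-butyldimethylsilyloxy)-2-(hydroxymethyl)-1,3,3-trimethylcyclohexane-1,2-diol
Product: 14 (1R,2R,4S)-4-(tert-butyldimethylsilyloxy)-1,2-dihydroxy-2,6,6-trimethylcyclohexane-1-carbaldehyde
Conditions: SO3·pyridine, DMSO, iPr2NEt, CH2Cl2, 0 °C
Reagents that add atoms: none
Why: Parikh–Doering oxidation affects only the primary C7 alcohol (the two tertiary hydroxyls cannot be oxidised and no glycol-cleaving oxidant is present), and the aldehyde has no α-hydrogen to epimerise.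

Step 11
Reactants: 14 (1R,2R,4S)-4-(tert-butyldimethylsilyloxy)-1,2-dihydroxy-2,6,6-trimethylcyclohexane-1-carbaldehyde; 15 ethyl (2E)-4-(diethoxyphosphoryl)-3-methylbut-2-enoate
Product: 17 ethyl (2E,4E)-5-[(1R,2R,4S)-4-(tert-butyldimethylsilyloxy)-1,2-dihydroxy-2,6,6-trimethylcyclohexyl]-3-methylpenta-2,4-dienoate, via lithiated phosphonate 16 (not isolated)
Conditions: LiN(SiMe3)2, THF–DMPU, −78 °C (forms 16, 3 equiv); then 14, −78 to 0 °C
Reagents that add atoms: none
Why: Horner–Wadsworth–Emmons olefination: the stabilised vinylogous phosphonate anion is too weakly basic to be consumed irreversibly by the tertiary hydroxyls and should give the E C7=C8 alkene, with C9=C10 expected mainly E and any 9Z isomer removed by chromatography.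

Step 12
Reactants: 17 ethyl (2E,4E)-5-[(1R,2R,4S)-4-(tert-butyldimethylsilyloxy)-1,2-dihydroxy-2,6,6-trimethylcyclohexyl]-3-methylpenta-2,4-dienoate
Product: 18 (2E,4E)-5-[(1R,2R,4S)-4-(tert-butyldimethylsilyloxy)-1,2-dihydroxy-2,6,6-trimethylcyclohexyl]-3-methylpenta-2,4-dien-1-ol
Conditions: iBu2AlH (5 equiv), CH2Cl2, −78 °C
Reagents that add atoms: none
Why: 1,2-Reduction of the dienoate gives the C11 allylic alcohol; the excess hydride allows for the two free hydroxyls.

Step 13
Reactants: 18 (2E,4E)-5-[(1R,2R,4S)-4-(tert-butyldimethylsilyloxy)-1,2-dihydroxy-2,6,6-trimethylcyclohexyl]-3-methylpenta-2,4-dien-1-ol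
Product: 19 (2E,4E)-5-[(1R,2R,4S)-4-(tert-butyldimethylsilyloxy)-1,2-dihydroxy-2,6,6-trimethylcyclohexyl]-3-methylpenta-2,4-dienal
Conditions: MnO2 (activated), CH2Cl2, rt
Reagents that add atoms: none
Why: MnO2 oxidises the primary allylic alcohol chemoselectively, and the tertiary allylic C6 hydroxyl cannot be oxidised.

Step 14
Reactants: 19 (2E,4E)-5-[(1R,2R,4S)-4-(tert-butyldimethylsilyloxy)-1,2-dihydroxy-2,6,6-trimethylcyclohexyl]-3-methylpenta-2,4-dienal; 5 diethyl [(2E)-3-iodo-2-methylprop-2-en-1-yl]phosphonate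
Product: 21 (1R,2R,4S)-4-(tert-butyldimethylsilyloxy)-1-[(1E,3E,5E,7E)-8-iodo-3,7-dimethylocta-1,3,5,7-tetraen-1-yl]-2,6,6-trimethylcyclohexane-1,2-diol, via lithiated iodoallylphosphonate 20 (not isolated)
Conditions: LiN(SiMe3)2, THF, −78 °C (forms 20, 3 equiv); then 19, −78 to 0 °C, dark
Reagents that add atoms: none
Why: Horner–Wadsworth–Emmons reaction of the allylic phosphonate anion with the enal should form the C11=C12 alkene E-selectively and brings in C13(Me)=C14–I with the geometry fixed in step 1.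

Step 15
Reactants: 21 (1R,2R,4S)-4-(tert-butyldimethylsilyloxy)-1-[(1E,3E,5E,7E)-8-iodo-3,7-dimethylocta-1,3,5,7-tetraen-1-yl]-2,6,6-trimethylcyclohexane-1,2-diol
Product: 22 (1R,2R,4S)-1-[(1E,3E,5E,7E)-8-iodo-3,7-dimethylocta-1,3,5,7-tetraen-1-yl]-2,6,6-trimethylcyclohexane-1,2,4-triol
Conditions: Bu4NF, THF, 0 °C to rt, dark
Reagents that add atoms: none
Why: Fluoride desilylation frees the C3 hydroxyl without acid, so the tertiary allylic C6 hydroxyl cannot ionise towards 3,6- or 5,8-ethers.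

Step 16
Reactants: 22 (1R,2R,4S)-1-[(1E,3E,5E,7E)-8-iodo-3,7-dimethylocta-1,3,5,7-tetraen-1-yl]-2,6,6-trimethylcyclohexane-1,2,4-triol; 23 (E)-1,2-bis(tributylstannyl)ethene
Product: 24 (1R,2R,4S)-1-[(1E,3E,5E,7E,9E)-3,7-dimethyl-10-(tributylstannyl)deca-1,3,5,7,9-pentaen-1-yl]-2,6,6-trimethylcyclohexane-1,2,4-triol
Conditions: PdCl2(MeCN)2 (5 mol %), iPr2NEt, DMF–THF, rt, dark; 23 in fourfold excess
Reagents that add atoms: none
Why: Stille coupling with retention at both alkenes adds the C15=C15' unit to C14', and the excess of the distannane should hold the reaction at mono-coupling.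

Step 17
Reactants: 22 (1R,2R,4S)-1-[(1E,3E,5E,7E)-8-iodo-3,7-dimethylocta-1,3,5,7-tetraen-1-yl]-2,6,6-trimethylcyclohexane-1,2,4-triol; 25 tetradecanoyl chloride
Product: 26 (1S,3R,4R)-3,4-dihydroxy-4-[(1E,3E,5E,7E)-8-iodo-3,7-dimethylocta-1,3,5,7-tetraen-1-yl]-3,5,5-trimethylcyclohexyl tetradecanoate
Conditions: pyridine, DMAP (cat.), CH2Cl2, 0 °C
Reagents that add atoms: none
Why: Acylation should occur only at the single secondary hydroxyl (C3), since the two tertiary hydroxyls are unreactive towards the acid chloride under these conditions.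

Step 18
Reactants: 26 (1S,3R,4R)-3,4-dihydroxy-4-[(1E,3E,5E,7E)-8-iodo-3,7-dimethylocta-1,3,5,7-tetraen-1-yl]-3,5,5-trimethylcyclohexyl tetradecanoate
Product: 27 (4S,8E,10E,12E,14E)-15-iodo-6,6,10,14-tetramethyl-2,7-dioxopentadeca-8,10,12,14-tetraen-4-yl tetradecanoate
Conditions: Pb(OAc)4 (1.2 equiv), pyridine, toluene–CH2Cl2, 0 °C to rt, dark
Reagents that add atoms: none
Why: Criegee glycol cleavage: the trans-diaxial ditertiary diol cannot form a cyclic plumbate but should fragment through the base-assisted acyclic mono-ester of tetravalent lead (as trans-decalin-9,10-diol and steroidal 5α,6β-diols do), opening the temporary ring to the C5 methyl ketone and the C6 tetraenyl ketone so that the β-acyloxy ketone never meets a base.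

Step 19
Reactants: 27 (4S,8E,10E,12E,14E)-15-iodo-6,6,10,14-tetramethyl-2,7-dioxopentadeca-8,10,12,14-tetraen-4-yl tetradecanoate; 24 (1R,2R,4S)-1-[(1E,3E,5E,7E,9E)-3,7-dimethyl-10-(tributylstannyl)deca-1,3,5,7,9-pentaen-1-yl]-2,6,6-trimethylcyclohexane-1,2,4-triol
Product: 28 (4S,8E,10E,12E,14E,16E,18E,20E,22E,24E)-6,6,10,14,19,23-hexamethyl-2,7-dioxo-25-[(1R,2R,4S)-1,2,4-trihydroxy-2,6,6-trimethylcyclohexyl]pentacosa-8,10,12,14,16,18,20,22,24-nonaen-4-yl tetradecanoate
Conditions: Pd2(dba)3·CHCl3 (5 mol %), AsPh3 (40 mol %), DMF–THF, rt, degassed, dark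
Reagents that add atoms: none
Why: Zerovalent palladium inserts into the C14–I bond of 27, stannane 24 transmetalates at C15, and reductive elimination forms the C14–C15 σ-bond; this is a Stille alkenyl–alkenyl cross-coupling, whose closest precedent is the union of polyenyl stannanes with alkenyl iodides in carotenoid synthesis. The step closes no ring and creates no stereocentre; both partners are defined E-alkenes and couple with retention at C14 and C15, so the all-E nonaene should arise directly. The selectivity needed is chemoselectivity, secured because 27 holds a single C(sp2)–I bond and 24 a single C(sp2)–Sn bond. The neutral, base-free, room-temperature conditions should leave the β-acyloxy ketone (C3–O/C5=O), the 1,6-diketone, the myristate and the free 3',5',6'-triol untouched. The weakly donating AsPh3 speeds transmetalation so that cross-coupling should outrun protodestannylation and homocoupling, and because both halves are already fully deprotected this step ends the synthesis.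

**Compound list**

1 | prop-2-yn-1-ol | C#CCO | starting material
2 | [(1E)-3-(dimethylalumanyloxy)-2-methylprop-1-en-1-yl]dimethylalumane | C[Al](C)/C=C(C)/CO[Al](C)C | intermediate
3 | (2E)-3-iodo-2-methylprop-2-en-1-ol | OC/C(C)=C/I | intermediate
4 | (1E)-3-bromo-1-iodo-2-methylprop-1-ene | BrC/C(C)=C/I | intermediate
5 | diethyl [(2E)-3-iodo-2-methylprop-2-en-1-yl]phosphonate | CCOP(=O)(OCC)C/C(C)=C/I | intermediate
6 | (4R,6R)-4-hydroxy-2,2,6-trimethylcyclohexan-1-one | C[C@@H]1C[C@@H](O)CC(C)(C)C1=O | starting material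
7 | (4R,6R)-4-(tert-butyldimethylsilyloxy)-2,2,6-trimethylcyclohexan-1-one | C[C@@H]1C[C@@H](O[Si](C)(C)C(C)(C)C)CC(C)(C)C1=O | intermediate
8 | lithium (4R)-4-(tert-butyldimethylsilyloxy)-2,6,6-trimethylcyclohex-1-en-1-olate | [Li+].CC1=C([O-])C(C)(C)C[C@H](O[Si](C)(C)C(C)(C)C)C1 | intermediate
9 | (4R)-4-(tert-butyldimethylsilyloxy)-2,6,6-trimethylcyclohex-1-en-1-yl trifluoromethanesulfonate | CC1=C(OS(=O)(=O)C(F)(F)F)C(C)(C)C[C@H](O[Si](C)(C)C(C)(C)C)C1 | intermediate
10 | methyl (4R)-4-(tert-butyldimethylsilyloxy)-2,6,6-trimethylcyclohex-1-ene-1-carboxylate | CC1=C(C(=O)OC)C(C)(C)C[C@H](O[Si](C)(C)C(C)(C)C)C1 | intermediate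
11 | [(4R)-4-(tert-butyldimethylsilyloxy)-2,6,6-trimethylcyclohex-1-en-1-yl]methanol | CC1=C(CO)C(C)(C)C[C@H](O[Si](C)(C)C(C)(C)C)C1 | intermediate
12 | [(1S,4S,6S)-4-(tert-butyldimethylsilyloxy)-2,2,6-trimethyl-7-oxabicyclo[4.1.0]heptan-1-yl]methanol (epoxide oxygen cis to the silyloxy group) | OC[C@@]1(O2)C(C)(C)C[C@H](O[Si](C)(C)C(C)(C)C)C[C@@]12C | intermediate
13 | (1R,2S,5S)-5-(tert-butyldimethylsilyloxy)-2-(hydroxymethyl)-1,3,3-trimethylcyclohexane-1,2-diol (trans-diaxial diol) | OC[C@@]1(O)C(C)(C)C[C@H](O[Si](C)(C)C(C)(C)C)C[C@@]1(C)O | intermediate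
14 | (1R,2R,4S)-4-(tert-butyldimethylsilyloxy)-1,2-dihydroxy-2,6,6-trimethylcyclohexane-1-carbaldehyde | O=C[C@@]1(O)C(C)(C)C[C@H](O[Si](C)(C)C(C)(C)C)C[C@@]1(C)O | intermediate
15 | ethyl (2E)-4-(diethoxyphosphoryl)-3-methylbut-2-enoate | CCOC(=O)/C=C(C)/CP(=O)(OCC)OCC | starting material
16 | lithium salt of the C4 carbanion of 15 | [Li+].CCOC(=O)/C=C(C)/[CH-]P(=O)(OCC)OCC | intermediate
17 | ethyl (2E,4E)-5-[(1R,2R,4S)-4-(tert-butyldimethylsilyloxy)-1,2-dihydroxy-2,6,6-trimethylcyclohexyl]-3-methylpenta-2,4-dienoate | CCOC(=O)/C=C(C)/C=C/[C@@]1(O)C(C)(C)C[C@H](O[Si](C)(C)C(C)(C)C)C[C@@]1(C)O | intermediate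
18 | (2E,4E)-5-[(1R,2R,4S)-4-(tert-butyldimethylsilyloxy)-1,2-dihydroxy-2,6,6-trimethylcyclohexyl]-3-methylpenta-2,4-dien-1-ol | OC/C=C(C)/C=C/[C@@]1(O)C(C)(C)C[C@H](O[Si](C)(C)C(C)(C)C)C[C@@]1(C)O | intermediate
19 | (2E,4E)-5-[(1R,2R,4S)-4-(tert-butyldimethylsilyloxy)-1,2-dihydroxy-2,6,6-trimethylcyclohexyl]-3-methylpenta-2,4-dienal | O=C/C=C(C)/C=C/[C@@]1(O)C(C)(C)C[C@H](O[Si](C)(C)C(C)(C)C)C[C@@]1(C)O | intermediate
20 | lithium salt of the C1 carbanion of 5 | [Li+].CCOP(=O)(OCC)[CH-]/C(C)=C/I | intermediate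
21 | (1R,2R,4S)-4-(tert-butyldimethylsilyloxy)-1-[(1E,3E,5E,7E)-8-iodo-3,7-dimethylocta-1,3,5,7-tetraen-1-yl]-2,6,6-trimethylcyclohexane-1,2-diol | I/C=C(C)/C=C/C=C(C)/C=C/[C@@]1(O)C(C)(C)C[C@H](O[Si](C)(C)C(C)(C)C)C[C@@]1(C)O | intermediate
22 | (1R,2R,4S)-1-[(1E,3E,5E,7E)-8-iodo-3,7-dimethylocta-1,3,5,7-tetraen-1-yl]-2,6,6-trimethylcyclohexane-1,2,4-triol | I/C=C(C)/C=C/C=C(C)/C=C/[C@@]1(O)C(C)(C)C[C@H](O)C[C@@]1(C)O | intermediate
23 | (E)-1,2-bis(tributylstannyl)ethene | CCCC[Sn](CCCC)(CCCC)/C=C/[Sn](CCCC)(CCCC)CCCC | starting material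
24 | (1R,2R,4S)-1-[(1E,3E,5E,7E,9E)-3,7-dimethyl-10-(tributylstannyl)deca-1,3,5,7,9-pentaen-1-yl]-2,6,6-trimethylcyclohexane-1,2,4-triol | CCCC[Sn](CCCC)(CCCC)/C=C/C=C(C)/C=C/C=C(C)/C=C/[C@@]1(O)C(C)(C)C[C@H](O)C[C@@]1(C)O | intermediate
25 | tetradecanoyl chloride | CCCCCCCCCCCCCC(=O)Cl | starting material
26 | (1S,3R,4R)-3,4-dihydroxy-4-[(1E,3E,5E,7E)-8-iodo-3,7-dimethylocta-1,3,5,7-tetraen-1-yl]-3,5,5-trimethylcyclohexyl tetradecanoate | I/C=C(C)/C=C/C=C(C)/C=C/[C@@]1(O)C(C)(C)C[C@H](OC(=O)CCCCCCCCCCCCC)C[C@@]1(C)O | intermediate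
27 | (4S,8E,10E,12E,14E)-15-iodo-6,6,10,14-tetramethyl-2,7-dioxopentadeca-8,10,12,14-tetraen-4-yl tetradecanoate | CCCCCCCCCCCCCC(=O)O[C@H](CC(C)=O)CC(C)(C)C(=O)/C=C/C(C)=C/C=C/C(C)=C/I | intermediate
28 | (4S,8E,10E,12E,14E,16E,18E,20E,22E,24E)-6,6,10,14,19,23-hexamethyl-2,7-dioxo-25-[(1R,2R,4S)-1,2,4-trihydroxy-2,6,6-trimethylcyclohexyl]pentacosa-8,10,12,14,16,18,20,22,24-nonaen-4-yl tetradecanoate | CCCCCCCCCCCCCC(=O)O[C@H](CC(C)=O)CC(C)(C)C(=O)/C=C/C(C)=C/C=C/C(C)=C/C=C/C=C(C)/C=C/C=C(C)/C=C/[C@@]1(O)C(C)(C)C[C@H](O)C[C@@]1(C)O | target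

**Step count and risks**

Total step count: 19. Longest linear sequence: 15 steps (steps 4 to 15, then 17, 18 and 19).

Most likely to fail, step 18. The trans-diaxial ditertiary diol of 26 fragments only slowly, so oxidation or acetoxylation of the electron-rich tetraenyl iodide by tetravalent lead may compete with the glycol cleavage. The fallback cleaves the glycol before the long chromophore exists; it sets out from 19 (and from 4 for the ylide) and comes back at 27. Desilylation of 19 with Bu4NF gives (2E,4E)-3-methyl-5-[(1R,2R,4S)-1,2,4-trihydroxy-2,6,6-trimethylcyclohexyl]penta-2,4-dienal F3. Acylation with 25 in pyridine gives the 3-O-myristate (1S,3R,4R)-3,4-dihydroxy-3,5,5-trimethyl-4-[(1E,3E)-3-methyl-5-oxopenta-1,3-dien-1-yl]cyclohexyl tetradecanoate F4. Pb(OAc)4 in pyridine, which the electron-poor dienal should tolerate in excess and over long times, gives the seco keto-dienal (4S,8E,10E)-6,6,10-trimethyl-2,7,12-trioxododeca-8,10-dien-4-yl tetradecanoate F5. Bromide 4 and PBu3 give tributyl[(2E)-3-iodo-2-methylprop-2-en-1-yl]phosphonium bromide F6, which one equivalent of LiN(SiMe3)2 in THF at −78 °C turns into the allylic ylide tributyl[(2E)-3-iodo-2-methylprop-2-en-1-ylidene]phosphorane F7. An E-selective Wittig reaction of F7 at the aldehyde of F5 gives 27; the allyl ylide is too weak a base to enolise the C5 ketone and expel the myristate.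

Second, step 9. Ionisation at C5 to a free tertiary cation may lead to non-stereospecific capture by water, elimination or a semipinacol shift, and the acid may remove the silyl ether too early. The fallback replaces intermolecular hydrolysis by intramolecular oxygen delivery; it sets out from 12 and comes back at 13. Boc2O and DMAP convert 12 into tert-butyl [(1S,4S,6S)-4-(tert-butyldimethylsilyloxy)-2,2,6-trimethyl-7-oxabicyclo[4.1.0]heptan-1-yl]methyl carbonate F1. BF3·OEt2 in CH2Cl2 at −78 °C makes the carbonate carbonyl oxygen, held on the face opposite to the epoxide oxygen by the C7 arm, attack C5 in a 6-endo opening with forced inversion. This gives the cis-fused cyclic carbonate 4a-hydroxy-7-(tert-butyldimethylsilyloxy)-5,5,8a-trimethylhexahydro-4H-benzo[d][1,3]dioxin-2-one F2 (configuration as in 13). K2CO3 in MeOH then removes the carbonate to give 13.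

Third, step 19. Protodestannylation and homocoupling of the long polyenylstannane, and E/Z scrambling under palladium, may outrun the cross-coupling. The fallback forms the same C14–C15 bond from a more robust boron nucleophile; it sets out from 22 and comes back at 28. Stille coupling of 22 with the ethene linchpin tributyl[(E)-2-(4,4,5,5-tetramethyl-1,3,2-dioxaborolan-2-yl)ethenyl]stannane F8 (PdCl2(MeCN)2, DMF) should react at tin only. This gives the pentaenyl pinacol boronate (1R,2R,4S)-1-[(1E,3E,5E,7E,9E)-3,7-dimethyl-10-(4,4,5,5-tetramethyl-1,3,2-dioxaborolan-2-yl)deca-1,3,5,7,9-pentaen-1-yl]-2,6,6-trimethylcyclohexane-1,2,4-triol F9. Suzuki–Miyaura coupling of F9 with 27 (Pd(PPh3)4, Tl2CO3, THF–H2O, rt, short contact to spare the β-acyloxy ketone) gives 28.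

Further compounds

F1 | step 9 | tert-butyl [(1S,4S,6S)-4-(tert-butyldimethylsilyloxy)-2,2,6-trimethyl-7-oxabicyclo[4.1.0]heptan-1-yl]methyl carbonate | CC(C)(C)OC(=O)OC[C@@]1(O2)C(C)(C)C[C@H](O[Si](C)(C)C(C)(C)C)C[C@@]12C
F2 | step 9 | 4a-hydroxy-7-(tert-butyldimethylsilyloxy)-5,5,8a-trimethylhexahydro-4H-benzo[d][1,3]dioxin-2-one (cis-fused, configuration as in 13) | O=C1OC[C@@]2(O)C(C)(C)C[C@H](O[Si](C)(C)C(C)(C)C)C[C@@]2(C)O1
F3 | step 18 | (2E,4E)-3-methyl-5-[(1R,2R,4S)-1,2,4-trihydroxy-2,6,6-trimethylcyclohexyl]penta-2,4-dienal | O=C/C=C(C)/C=C/[C@@]1(O)C(C)(C)C[C@H](O)C[C@@]1(C)O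
F4 | step 18 | (1S,3R,4R)-3,4-dihydroxy-3,5,5-trimethyl-4-[(1E,3E)-3-methyl-5-oxopenta-1,3-dien-1-yl]cyclohexyl tetradecanoate | O=C/C=C(C)/C=C/[C@@]1(O)C(C)(C)C[C@H](OC(=O)CCCCCCCCCCCCC)C[C@@]1(C)O
F5 | step 18 | (4S,8E,10E)-6,6,10-trimethyl-2,7,12-trioxododeca-8,10-dien-4-yl tetradecanoate | CCCCCCCCCCCCCC(=O)O[C@H](CC(C)=O)CC(C)(C)C(=O)/C=C/C(C)=C/C=O
F6 | step 18 | tributyl[(2E)-3-iodo-2-methylprop-2-en-1-yl]phosphonium bromide | CCCC[P+](CCCC)(CCCC)C/C(C)=C/I.[Br-]
F7 | step 18 | tributyl[(2E)-3-iodo-2-methylprop-2-en-1-ylidene]phosphorane | CCCC[P+](CCCC)(CCCC)[CH-]/C(C)=C/I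
F8 | step 19 | tributyl[(E)-2-(4,4,5,5-tetramethyl-1,3,2-dioxaborolan-2-yl)ethenyl]stannane | CCCC[Sn](CCCC)(CCCC)/C=C/B1OC(C)(C)C(C)(C)O1
F9 | step 19 | (1R,2R,4S)-1-[(1E,3E,5E,7E,9E)-3,7-dimethyl-10-(4,4,5,5-tetramethyl-1,3,2-dioxaborolan-2-yl)deca-1,3,5,7,9-pentaen-1-yl]-2,6,6-trimethylcyclohexane-1,2,4-triol | CC1(C)OB(/C=C/C=C(C)/C=C/C=C(C)/C=C/[C@@]2(O)C(C)(C)C[C@H](O)C[C@@]2(C)O)OC1(C)C
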